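**Retrosynthetic overview**
1. The target is two (2S)-flavanones joined by a diaryl ether from the C3′ oxygen of the 7-O-methyl unit's B ring to C4′ of the 5,7-dihydroxy unit's B ring; the last disconnection is removal of four O-benzyl groups.
2. Key disconnection: the O1–C2 bond of the pyranone of the 5,7-dihydroxy unit (the last ring), opened to an acyclic, E/Z-mixed 2-hydroxyaryl alkylidene β-keto ester with a temporary CO2tBu on C3. A bifunctional cinchona thiourea closes it by 6-endo oxa-Michael addition to the (S) centre, and acid expels the CO2tBu in the same flask.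
3. Enabling feature: in that ring the phenolic O1 is ortho to the aryl ketone C4, and C3 is a methylene between C4=O and C2, so it can carry a traceless ester that activates C2 and gives the catalyst a two-point handle. C2 is the ring's only stereocentre, and the phloroglucinol A ring offers two equivalent ortho oxygens, so there is no regiochemical question.
4. The alkylidene comes from Knoevenagel union of a phloroacetophenone-derived β-keto ester with a B-ring aldehyde that already carries the first flavanone. That flavanone is made the same way from the other formyl group of a differentiated (CHO/dioxolane) diaryl ether built by Ullmann coupling.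
5. Ring order: the benzene rings are bought; pyranone of the 7-O-methyl unit (step 5); pyranone of the 5,7-dihydroxy unit last (step 9).

Key step: step 9

Assumption: the quinidine-derived member of the cinchona thiourea pair is taken to give the (2S) flavanone; if the sense is the reverse on these substrates, the quinine-derived pseudoenantiomer replaces it in steps 5 and 9 and nothing else changes.

**Step 1**
Reactants: 1 4-(benzyloxy)-3-hydroxybenzaldehyde; 2 2-(4-bromophenyl)-1,3-dioxolane
Product: 3 4-(benzyloxy)-3-[4-(1,3-dioxolan-2-yl)phenoxy]benzaldehyde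
Conditions: CuI (10 mol%), N,N-dimethylglycine·HCl (30 mol%), Cs2CO3 (2 equiv), 1,4-dioxane, 90 °C
Reagents that add atoms: none
Why: Ullmann-type Cu(I)-catalysed diaryl ether coupling of the phenoxide of 1 with the aryl bromide should proceed without touching the non-enolisable aldehyde, the benzyl ether or the base-stable dioxolane, and it delivers the two formyl carbons already differentiated (one free, one masked).

**Step 2**
Reactants: 4 1-(2,6-dihydroxy-4-methoxyphenyl)ethan-1-one
Product: 5 1-[2-(benzyloxy)-6-hydroxy-4-methoxyphenyl]ethan-1-one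
Conditions: BnBr (1.05 equiv), K2CO3 (1.1 equiv), acetone, reflux
Reagents that add atoms: benzyl bromide, BrCc1ccccc1
Why: Williamson etherification of one of the two equivalent phenols, after which the remaining hydroxyl is tied up in a hydrogen bond to the acetyl group and reacts far more slowly, so the mono-ether should predominate.

**Step 3**
Reactants: 5 1-[2-(benzyloxy)-6-hydroxy-4-methoxyphenyl]ethan-1-one
Product: 6 tert-butyl 3-[2-(benzyloxy)-6-hydroxy-4-methoxyphenyl]-3-oxopropanoate
Conditions: LiHMDS (3.3 equiv), THF, −78 °C; Boc2O (1.1 equiv), −78 → 0 °C; cold 1 M HCl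
Reagents that add atoms: di-tert-butyl dicarbonate, CC(C)(C)OC(=O)OC(=O)OC(C)(C)C
Why: Claisen-type C-acylation of the lithium phenoxide–enolate dianion with Boc2O (the third equivalent of base is consumed by the more acidic β-keto ester product), a reaction type known for o-hydroxyacetophenone polyanions and acylating agents; any aryl carbonate from O-acylation is expected to converge by O→C acyl transfer under the excess base.

**Step 4**
Reactants: 3 4-(benzyloxy)-3-[4-(1,3-dioxolan-2-yl)phenoxy]benzaldehyde; 6 tert-butyl 3-[2-(benzyloxy)-6-hydroxy-4-methoxyphenyl]-3-oxopropanoate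
Product: 7 tert-butyl 2-[2-(benzyloxy)-6-hydroxy-4-methoxybenzoyl]-3-{4-(benzyloxy)-3-[4-(1,3-dioxolan-2-yl)phenoxy]phenyl}prop-2-enoate (E/Z mixture)
Conditions: piperidine (0.2 equiv), AcOH (0.2 equiv), 4 Å MS, toluene, rt → 40 °C
Reagents that add atoms: none
Why: Knoevenagel condensation under buffered piperidinium acetate with removal of water; 2-hydroxyaryl alkylidene β-keto esters of this class are isolable because they do not cyclise without a bifunctional catalyst, the dioxolane is inert to the buffer, and no stereocentre is formed so the E/Z mixture is taken on as such.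

**Step 5**
Reactants: 7 tert-butyl 2-[2-(benzyloxy)-6-hydroxy-4-methoxybenzoyl]-3-{4-(benzyloxy)-3-[4-(1,3-dioxolan-2-yl)phenoxy]phenyl}prop-2-enoate
Product: 10 4-{2-(benzyloxy)-5-[(2S)-5-(benzyloxy)-7-methoxy-4-oxochroman-2-yl]phenoxy}benzaldehyde, via cyclised tert-butyl 4-oxochromane-3-carboxylate 8 (not isolated), via decarboxylated dioxolane flavanone 9 (not isolated)
Conditions: quinidine-derived thiourea 1-[3,5-bis(trifluoromethyl)phenyl]-3-[(9R)-6′-methoxycinchonan-9-yl]thiourea (10 mol%), toluene, −25 °C; then TsOH·H2O (1 equiv), 80 °C; then acetone/H2O (4:1), rt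
Reagents that add atoms: water, O
Why: Bifunctional cinchona-thiourea-catalysed intramolecular oxa-Michael addition (6-endo-trig) in which the catalyst-bound phenoxide adds to one face of the β-carbon and so sets C2 of the first flavanone as S under catalyst control, followed in the same flask by acid cleavage of the tert-butyl ester, decarboxylation of the β-keto acid and hydrolysis of the dioxolane, none of which should touch the benzyl ethers.

**Step 6**
Reactants: 11 1-(2,4,6-trihydroxyphenyl)ethan-1-one
Product: 12 1-[2,4-bis(benzyloxy)-6-hydroxyphenyl]ethan-1-one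
Conditions: BnBr (2.1 equiv), K2CO3 (2.2 equiv), DMF, rt
Reagents that add atoms: benzyl bromide, BrCc1ccccc1
Why: Williamson etherification in which the non-chelated 4-OH and one of the two equivalent ortho hydroxyls are benzylated while the last hydroxyl, hydrogen-bonded to the acetyl group, should stay free.

**Step 7**
Reactants: 12 1-[2,4-bis(benzyloxy)-6-hydroxyphenyl]ethan-1-one
Product: 13 tert-butyl 3-[2,4-bis(benzyloxy)-6-hydroxyphenyl]-3-oxopropanoate
Conditions: LiHMDS (3.3 equiv), THF, −78 °C; Boc2O (1.1 equiv), −78 → 0 °C; cold 1 M HCl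
Reagents that add atoms: di-tert-butyl dicarbonate, CC(C)(C)OC(=O)OC(=O)OC(C)(C)C
Why: Claisen-type C-acylation of the lithium dianion with Boc2O, exactly as in step 3.

**Step 8**
Reactants: 10 4-{2-(benzyloxy)-5-[(2S)-5-(benzyloxy)-7-methoxy-4-oxochroman-2-yl]phenoxy}benzaldehyde; 13 tert-butyl 3-[2,4-bis(benzyloxy)-6-hydroxyphenyl]-3-oxopropanoate
Product: 14 tert-butyl 2-[2,4-bis(benzyloxy)-6-hydroxybenzoyl]-3-(4-{2-(benzyloxy)-5-[(2S)-5-(benzyloxy)-7-methoxy-4-oxochroman-2-yl]phenoxy}phenyl)prop-2-enoate (E/Z mixture)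
Conditions: piperidine (0.2 equiv), AcOH (0.4 equiv), 4 Å MS, toluene, rt → 40 °C
Reagents that add atoms: none
Why: Knoevenagel condensation under the same mild buffer, in which the flavanone of 10 is expected to keep its configuration because it has no free 4′-hydroxyl (no quinone-methide path) and the medium is too weakly basic for retro-oxa-Michael opening, while product 14 does not cyclise in the absence of the bifunctional catalyst.

**Step 9**
Reactants: 14 tert-butyl 2-[2,4-bis(benzyloxy)-6-hydroxybenzoyl]-3-(4-{2-(benzyloxy)-5-[(2S)-5-(benzyloxy)-7-methoxy-4-oxochroman-2-yl]phenoxy}phenyl)prop-2-enoate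
Product: 16 (2S)-5,7-bis(benzyloxy)-2-(4-{2-(benzyloxy)-5-[(2S)-5-(benzyloxy)-7-methoxy-4-oxochroman-2-yl]phenoxy}phenyl)chroman-4-one, via cyclised tert-butyl 4-oxochromane-3-carboxylate 15 (not isolated)
Conditions: quinidine-derived thiourea 1-[3,5-bis(trifluoromethyl)phenyl]-3-[(9R)-6′-methoxycinchonan-9-yl]thiourea (10 mol%), toluene, −25 °C; then TsOH·H2O (1 equiv), 80 °C
Reagents that add atoms: none
Why: The quinuclidine nitrogen of the catalyst deprotonates and hydrogen-bonds the single free phenol of 14 while the thiourea clamps the two carbonyls of the alkylidene β-keto ester, the phenoxide adds to the β-carbon to give the enol(ate) 15, and TsOH then ionises the tert-butyl ester (isobutene) so that the β-keto acid loses CO2, which removes the activating group and shuts off retro-oxa-Michael reversal. The closest known reaction type is the bifunctional cinchona-thiourea-catalysed intramolecular oxa-Michael addition of 2-hydroxyaryl alkylidene β-keto esters to flavanones with in-flask acid decarboxylation. The pyranone is closed by O1–C2 bond formation in a 6-endo-trig mode. The new C2 centre is set as S by the catalyst through face selection at the β-carbon inside the ion-paired, doubly hydrogen-bonded complex, and the existing stereocentre lies far away across the diaryl ether and is not expected to bias the closure, so the catalyst that served in step 5 is used again. The step is stereoconvergent in that the E and Z isomers of 14 are expected to interconvert under the catalyst by reversible conjugate addition and to drain through the same closure, and the C3 epimers and enol form of 15 all collapse to one compound on decarboxylation. The step needs enantioface selectivity and chemoselectivity, secured by the single free phenol (the para oxygen is benzylated so that no vinylogous phenoxide deactivates the enone, and either ortho oxygen of the phloroglucinol ring would give the same skeleton) and by the first flavanone lacking a free 4′-hydroxyl, so that the weak base at −25 °C should not open it.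

**Step 10**
Reactants: 16 (2S)-5,7-bis(benzyloxy)-2-(4-{2-(benzyloxy)-5-[(2S)-5-(benzyloxy)-7-methoxy-4-oxochroman-2-yl]phenoxy}phenyl)chroman-4-one
Product: 17 7-O-methyltetrahydroochnaflavone
Conditions: H2 (1 atm), 10% Pd/C, EtOAc/MeOH (1:1), rt
Reagents that add atoms: none
Why: Catalytic hydrogenolysis of the four benzyl aryl ethers under neutral conditions at 1 atm, which is standard for polyhydroxyflavanones and should leave the aryl ketones, the benzylic C2–O bonds, the methyl ether and both stereocentres untouched.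

**Compound list**
1 | 4-(benzyloxy)-3-hydroxybenzaldehyde | O=Cc1ccc(OCc2ccccc2)c(O)c1 | starting material
2 | 2-(4-bromophenyl)-1,3-dioxolane | Brc1ccc(cc1)C1OCCO1 | starting material
3 | 4-(benzyloxy)-3-[4-(1,3-dioxolan-2-yl)phenoxy]benzaldehyde | O=Cc1ccc(OCc2ccccc2)c(Oc2ccc(cc2)C2OCCO2)c1 | intermediate
4 | 1-(2,6-dihydroxy-4-methoxyphenyl)ethan-1-one | CC(=O)c1c(O)cc(OC)cc1O | starting material
5 | 1-[2-(benzyloxy)-6-hydroxy-4-methoxyphenyl]ethan-1-one | CC(=O)c1c(O)cc(OC)cc1OCc1ccccc1 | intermediate
6 | tert-butyl 3-[2-(benzyloxy)-6-hydroxy-4-methoxyphenyl]-3-oxopropanoate | CC(C)(C)OC(=O)CC(=O)c1c(O)cc(OC)cc1OCc1ccccc1 | intermediate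
7 | tert-butyl 2-[2-(benzyloxy)-6-hydroxy-4-methoxybenzoyl]-3-{4-(benzyloxy)-3-[4-(1,3-dioxolan-2-yl)phenoxy]phenyl}prop-2-enoate, E/Z mixture | CC(C)(C)OC(=O)C(=Cc1ccc(OCc2ccccc2)c(Oc2ccc(cc2)C2OCCO2)c1)C(=O)c1c(O)cc(OC)cc1OCc1ccccc1 | intermediate
8 | tert-butyl (2S)-5-(benzyloxy)-2-{4-(benzyloxy)-3-[4-(1,3-dioxolan-2-yl)phenoxy]phenyl}-7-methoxy-4-oxochromane-3-carboxylate, C3 epimers and enol form, not isolated | COc1cc(OCc3ccccc3)c2c(c1)O[C@H](c1ccc(OCc3ccccc3)c(Oc3ccc(cc3)C3OCCO3)c1)C(C(=O)OC(C)(C)C)C2=O | intermediate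
9 | (2S)-5-(benzyloxy)-2-{4-(benzyloxy)-3-[4-(1,3-dioxolan-2-yl)phenoxy]phenyl}-7-methoxychroman-4-one, not isolated | COc1cc(OCc3ccccc3)c2c(c1)O[C@H](c1ccc(OCc3ccccc3)c(Oc3ccc(cc3)C3OCCO3)c1)CC2=O | intermediate
10 | 4-{2-(benzyloxy)-5-[(2S)-5-(benzyloxy)-7-methoxy-4-oxochroman-2-yl]phenoxy}benzaldehyde | COc1cc(OCc3ccccc3)c2c(c1)O[C@H](c1ccc(OCc3ccccc3)c(Oc3ccc(C=O)cc3)c1)CC2=O | intermediate
11 | 1-(2,4,6-trihydroxyphenyl)ethan-1-one | CC(=O)c1c(O)cc(O)cc1O | starting material
12 | 1-[2,4-bis(benzyloxy)-6-hydroxyphenyl]ethan-1-one | CC(=O)c1c(O)cc(OCc2ccccc2)cc1OCc1ccccc1 | intermediate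
13 | tert-butyl 3-[2,4-bis(benzyloxy)-6-hydroxyphenyl]-3-oxopropanoate | CC(C)(C)OC(=O)CC(=O)c1c(O)cc(OCc2ccccc2)cc1OCc1ccccc1 | intermediate
14 | tert-butyl 2-[2,4-bis(benzyloxy)-6-hydroxybenzoyl]-3-(4-{2-(benzyloxy)-5-[(2S)-5-(benzyloxy)-7-methoxy-4-oxochroman-2-yl]phenoxy}phenyl)prop-2-enoate, E/Z mixture | COc1cc(OCc3ccccc3)c2c(c1)O[C@H](c1ccc(OCc3ccccc3)c(Oc3ccc(C=C(C(=O)OC(C)(C)C)C(=O)c4c(O)cc(OCc5ccccc5)cc4OCc4ccccc4)cc3)c1)CC2=O | intermediate
15 | tert-butyl (2S)-5,7-bis(benzyloxy)-2-(4-{2-(benzyloxy)-5-[(2S)-5-(benzyloxy)-7-methoxy-4-oxochroman-2-yl]phenoxy}phenyl)-4-oxochromane-3-carboxylate, C3 epimers and enol form, not isolated | COc1cc(OCc3ccccc3)c2c(c1)O[C@H](c1ccc(OCc3ccccc3)c(Oc3ccc([C@@H]4C(C(=O)OC(C)(C)C)C(=O)c5c(OCc6ccccc6)cc(OCc6ccccc6)cc5O4)cc3)c1)CC2=O | intermediate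
16 | (2S)-5,7-bis(benzyloxy)-2-(4-{2-(benzyloxy)-5-[(2S)-5-(benzyloxy)-7-methoxy-4-oxochroman-2-yl]phenoxy}phenyl)chroman-4-one | COc1cc(OCc3ccccc3)c2c(c1)O[C@H](c1ccc(OCc3ccccc3)c(Oc3ccc([C@@H]4CC(=O)c5c(OCc6ccccc6)cc(OCc6ccccc6)cc5O4)cc3)c1)CC2=O | intermediate
17 | 7-O-methyltetrahydroochnaflavone, (2S)-5,7-dihydroxy-2-(4-{2-hydroxy-5-[(2S)-5-hydroxy-7-methoxy-4-oxochroman-2-yl]phenoxy}phenyl)chroman-4-one | COc1cc(O)c2c(c1)O[C@H](c1ccc(O)c(Oc3ccc([C@@H]4CC(=O)c5c(O)cc(O)cc5O4)cc3)c1)CC2=O | target

**Totals**
Total step count: 10.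
Longest linear sequence: 7 steps (steps 2, 3, 4, 5, 8, 9, 10, from compound 4).

**Three steps most likely to fail**

Step 9. Facial selectivity of the oxa-Michael closure may be too low on this hindered 6′-benzyloxy substrate, or the new centre may erode by retro-oxa-Michael reversal or acid-promoted benzylic ionisation before decarboxylation is complete. The fallback sets out from 10 and 12 and comes back at 16; it moves the stereo-determining event into an intermolecular aldol reaction and closes the same ring last by a stereospecific substitution. Ketone 12 is silylated on the phenol and on the enol oxygen (TMSOTf, Et3N, CH2Cl2, 0 °C) to give {3,5-bis(benzyloxy)-2-[1-(trimethylsilyloxy)ethenyl]phenoxy}trimethylsilane F1. A Lewis-base-catalysed enantioselective Mukaiyama aldol addition of F1 to aldehyde 10 (SiCl4, chiral bisphosphoramide of the enantiomeric series that gives the R carbinol, CH2Cl2, −78 °C; aqueous KF/NaHCO3 work-up, which also frees the phenol) should give (2S)-5-(benzyloxy)-2-[4-(benzyloxy)-3-(4-{(1R)-3-[2,4-bis(benzyloxy)-6-hydroxyphenyl]-1-hydroxy-3-oxopropyl}phenoxy)phenyl]-7-methoxychroman-4-one F2. Intramolecular Mitsunobu etherification of F2 (PPh3, DIAD, THF, 0 °C) is expected to close O1–C2 with inversion and so deliver 16.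

Step 8. The secondary amine may open and re-close the flavanone that is already present, eroding its C2 configuration, or the product alkylidene may cyclise prematurely without stereocontrol. The fallback sets out from 7 and comes back at 16; it changes the order of events so that no stereocentre exists while an amine is present. The dioxolane of 7 is hydrolysed selectively (PPTS, acetone/H2O, 40 °C) to tert-butyl 2-[2-(benzyloxy)-6-hydroxy-4-methoxybenzoyl]-3-[4-(benzyloxy)-3-(4-formylphenoxy)phenyl]prop-2-enoate F3. Knoevenagel condensation of F3 with 13 (piperidine/AcOH, 4 Å MS, toluene, rt) gives tert-butyl 2-[2,4-bis(benzyloxy)-6-hydroxybenzoyl]-3-[4-(2-(benzyloxy)-5-{2-[2-(benzyloxy)-6-hydroxy-4-methoxybenzoyl]-3-tert-butoxy-3-oxoprop-1-en-1-yl}phenoxy)phenyl]prop-2-enoate F4. The same thiourea (20 mol%, toluene, −25 °C) then closes both pyranones in one operation to di-tert-butyl bis(4-oxochromane-3-carboxylate) F5, which is not isolated, and TsOH at 80 °C removes both ester groups to give 16. A double catalyst-controlled closure should also enrich the desired (S,S) isomer statistically, at the price of a minor diastereomer to be removed.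

Step 7 (step 3 shares the mechanism; step 7 is named because its product feeds the key step directly). O-acylation or double acylation of the dianion may compete with C-acylation, or the hindered enolate may convert poorly. The fallback sets out from 12 and comes back at 13; it makes the C–C bond intramolecularly. Phenol 12 is converted (Boc2O, Et3N, DMAP cat., MeCN, rt) into 2-acetyl-3,5-bis(benzyloxy)phenyl tert-butyl carbonate F6. Treating F6 with LiHMDS (2.2 equiv, THF, −78 → 0 °C) should bring about an anionic O→C acyl transfer of Baker–Venkataraman type, in which the ketone enolate attacks the neighbouring carbonate and expels the phenoxide, to give 13.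

**Further compounds**
F1 | step 9 | {3,5-bis(benzyloxy)-2-[1-(trimethylsilyloxy)ethenyl]phenoxy}trimethylsilane | C=C(O[Si](C)(C)C)c1c(O[Si](C)(C)C)cc(OCc2ccccc2)cc1OCc1ccccc1
F2 | step 9 | (2S)-5-(benzyloxy)-2-[4-(benzyloxy)-3-(4-{(1R)-3-[2,4-bis(benzyloxy)-6-hydroxyphenyl]-1-hydroxy-3-oxopropyl}phenoxy)phenyl]-7-methoxychroman-4-one | COc1cc(OCc3ccccc3)c2c(c1)O[C@H](c1ccc(OCc3ccccc3)c(Oc3ccc([C@H](O)CC(=O)c4c(O)cc(OCc5ccccc5)cc4OCc4ccccc4)cc3)c1)CC2=O
F3 | step 8 | tert-butyl 2-[2-(benzyloxy)-6-hydroxy-4-methoxybenzoyl]-3-[4-(benzyloxy)-3-(4-formylphenoxy)phenyl]prop-2-enoate | CC(C)(C)OC(=O)C(=Cc1ccc(OCc2ccccc2)c(Oc2ccc(C=O)cc2)c1)C(=O)c1c(O)cc(OC)cc1OCc1ccccc1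
F4 | step 8 | tert-butyl 2-[2,4-bis(benzyloxy)-6-hydroxybenzoyl]-3-[4-(2-(benzyloxy)-5-{2-[2-(benzyloxy)-6-hydroxy-4-methoxybenzoyl]-3-tert-butoxy-3-oxoprop-1-en-1-yl}phenoxy)phenyl]prop-2-enoate | CC(C)(C)OC(=O)C(=Cc1ccc(OCc2ccccc2)c(Oc2ccc(C=C(C(=O)OC(C)(C)C)C(=O)c3c(O)cc(OCc4ccccc4)cc3OCc3ccccc3)cc2)c1)C(=O)c1c(O)cc(OC)cc1OCc1ccccc1
F5 | step 8 | tert-butyl (2S)-5,7-bis(benzyloxy)-2-(4-{2-(benzyloxy)-5-[(2S)-5-(benzyloxy)-3-(tert-butoxycarbonyl)-7-methoxy-4-oxochroman-2-yl]phenoxy}phenyl)-4-oxochromane-3-carboxylate | COc1cc(OCc3ccccc3)c2c(c1)O[C@H](c1ccc(OCc3ccccc3)c(Oc3ccc([C@@H]4C(C(=O)OC(C)(C)C)C(=O)c5c(OCc6ccccc6)cc(OCc6ccccc6)cc5O4)cc3)c1)C(C(=O)OC(C)(C)C)C2=O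
F6 | step 7 | 2-acetyl-3,5-bis(benzyloxy)phenyl tert-butyl carbonate | CC(=O)c1c(OC(=O)OC(C)(C)C)cc(OCc2ccccc2)cc1OCc1ccccc1
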